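**Plan**
- The first disconnection is the O–CH3 bond of the C2 methoxy group, which leads back to the 4-hydroxy-2-pyranone form of the ring.
- The ring is then opened at C4–C5 and O1–C2. Atoms C5–C6–O1 are the enol of an ethyl ketone with the side chain on C6, atoms C2–C3–C4 are a methylmalonyl unit, and each half carries one ring methyl. This pairing of a C–C–O dinucleophile with a C–C–C diacyl electrophile is what makes a [3+3] annulation possible.
- The enol silane goes back to a vinyl ketone (1,4-hydrosilylation fixes the double bond toward C5), then to an aldehyde and a vinyl Grignard reagent, then to a terminal alkene. The chain is cut between C3 and C4 of the undecyl unit (epoxide CH2 to Grignard carbon).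
- Forward, the chain is assembled first by epoxide opening and taken through acetate, aldehyde, vinyl ketone and enol silane. The only ring closes in step 8, and O-methylation finishes the route.
- The single stereocentre (S, acetoxy carbon) is taken from (S)-propylene oxide, and no later step breaks a bond at it.

Key step: step 8

Assumption: the trioxolane carbon in step 3, the carbinol carbon in step 4 and the two methyl-bearing carbons of 14 are carried as mixtures, since all of them are removed or become sp2 centres in the same or the next step. Methylmalonyl dichloride is prepared fresh because it hydrolyses readily.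

**Route**

Step 1
Reactants: 1 10-bromodec-1-ene; 2 (S)-propylene oxide
Product: 4 (S)-tridec-12-en-2-ol, via dec-9-en-1-ylmagnesium bromide 3 (not isolated)
Conditions: Mg, THF, rt to 40 °C; then CuI (10 mol%), 2, THF, −30 °C to 0 °C; aq. NH4Cl
Reagents that add atoms: none
Why: Copper-catalysed Grignard opening of a terminal epoxide, in which the organocopper species from 3 and CuI attacks the unsubstituted CH2 carbon of 2 in an SN2 fashion, so the ten-carbon alkenyl chain joins the three-carbon epoxide without breaking a bond to the stereocentre, whose S configuration becomes that of C2 in the thirteen-carbon alcohol 4.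

Step 2
Reactants: 4 (S)-tridec-12-en-2-ol
Product: 5 (S)-tridec-12-en-2-yl acetate
Conditions: Ac2O, pyridine, DMAP (cat.), CH2Cl2, 0 °C to rt
Reagents that add atoms: acetic anhydride, CC(=O)OC(C)=O
Why: DMAP-catalysed acylation of a secondary alcohol at oxygen leaves the C–O bond, and therefore the configuration, intact and installs the acetate present in the target.

Step 3
Reactants: 5 (S)-tridec-12-en-2-yl acetate
Product: 7 (S)-12-oxododecan-2-yl acetate, via ozonide 6 (not isolated)
Conditions: O3, CH2Cl2, −78 °C; then PPh3, −78 °C to rt
Reagents that add atoms: ozone, [O-][O+]=O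
Why: Ozonolysis with reductive work-up (1,3-dipolar cycloaddition, Criegee rearrangement to the 1,2,4-trioxolane, reduction by PPh3) should cut the terminal alkene to the aldehyde with loss of one carbon as formaldehyde, while the acetate and its stereocentre stay untouched.

Step 4
Reactants: 7 (S)-12-oxododecan-2-yl acetate; 8 vinylmagnesium bromide
Product: 9 (2S)-12-hydroxytetradec-13-en-2-yl acetate (mixture of C12 epimers)
Conditions: 8 (1.1 equiv), THF, −78 °C; aq. NH4Cl
Reagents that add atoms: none
Why: Grignard 1,2-addition to an aldehyde, which at −78 °C with a small excess of reagent should be much faster than attack on the secondary acetate; the new carbinol centre is formed without control and is removed in step 5.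

Step 5
Reactants: 9 (2S)-12-hydroxytetradec-13-en-2-yl acetate
Product: 10 (S)-12-oxotetradec-13-en-2-yl acetate
Conditions: Dess–Martin periodinane, CH2Cl2, 0 °C to rt
Reagents that add atoms: none
Why: Dess–Martin oxidation of a secondary allylic alcohol runs under mild, non-basic conditions that spare the acetate and limit polymerisation of the vinyl ketone, which is used without storage.

Step 6
Reactants: 10 (S)-12-oxotetradec-13-en-2-yl acetate
Product: 11 (2S,12Z)-12-(triethylsilyloxy)tetradec-12-en-2-yl acetate
Conditions: Et3SiH, RhCl(PPh3)3 (1 mol%), toluene, 50 °C
Reagents that add atoms: triethylsilane, CC[SiH](CC)CC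
Why: Rhodium-catalysed 1,4-hydrosilylation of an α,β-unsaturated ketone with a monohydrosilane delivers hydride to the terminal carbon and silicon to oxygen through the s-cis enone, so the enol double bond should lie only between C12 and C13 (Z expected), with the acetate inert.

Step 7
Reactants: 12 methylmalonic acid
Product: 13 methylmalonyl dichloride
Conditions: SOCl2 (neat), 50 °C; distillation under reduced pressure
Reagents that add atoms: thionyl chloride, O=S(Cl)Cl
Why: Acid chloride formation through the acyl chlorosulfite gives only gaseous by-products, and the moderate temperature stays below that at which the malonic acid decarboxylates.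

Step 8
Reactants: 11 (2S,12Z)-12-(triethylsilyloxy)tetradec-12-en-2-yl acetate; 13 methylmalonyl dichloride
Product: 15 (S)-11-(4-hydroxy-3,5-dimethyl-2-oxo-2H-pyran-6-yl)undecan-2-yl acetate, via diketo acid chloride 14 (not isolated)
Conditions: 13 (1.1 equiv), Et2O, −78 °C to rt
Reagents that add atoms: none
Why: The enol carbon C13 of 11 attacks one acyl chloride of 13 (or the chlorocarbonyl ketene formed from it by loss of HCl), which makes ring bond C4–C5, releases Et3SiCl and gives 14; the enol oxygen of the chain-bearing ketone of 14 then attacks the second acyl chloride, making O1–C2 with loss of HCl, and tautomerisation gives the 4-hydroxy-2-pyranone. The closest known reaction type is the [3+3] synthesis of 4-hydroxy-2-pyranones from silyl enol ethers and malonyl dichlorides. The one ring is closed by a 6-exo-trig lactonisation (O-acylation). No stereocentre is created, because both methyl-bearing carbons end as sp2 ring atoms, and the acetoxy carbon is remote and not enolisable. The step needs C-acylation on the methyl side of the ketone and not on the chain side, which the position of the enol double bond set in step 6 secures even though the two α-CH2 groups of the parent ketone are almost indistinguishable. The secondary acetate does not react with acid chlorides, and if O-acylation came first the same ring would still result.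

Step 9
Reactants: 15 (S)-11-(4-hydroxy-3,5-dimethyl-2-oxo-2H-pyran-6-yl)undecan-2-yl acetate
Product: 17 (S)-11-(6-methoxy-3,5-dimethyl-4-oxo-4H-pyran-2-yl)undecan-2-yl acetate, via methoxypyrylium triflate 16 (not isolated)
Conditions: MeOTf, CH2Cl2, 0 °C to rt; then aq. NaHCO3
Reagents that add atoms: methyl trifluoromethanesulfonate, COS(=O)(=O)C(F)(F)F
Why: Regioselective O-methylation of a neutral 4-hydroxy-2-pyranone by a hard methyl sulfonate should take place at the more basic C2 carbonyl oxygen to give the 4-hydroxy-2-methoxypyrylium salt, which loses its O–H proton on bicarbonate work-up to give the 2-methoxy-4-pyranone; the acetate carbonyl is far less nucleophilic and the stereocentre is not involved.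

**Compound list**
1 | 10-bromodec-1-ene | C=CCCCCCCCCBr | starting material
2 | (S)-propylene oxide, (S)-2-methyloxirane | C[C@H]1CO1 | starting material
3 | dec-9-en-1-ylmagnesium bromide | C=CCCCCCCCC[Mg]Br | intermediate
4 | (S)-tridec-12-en-2-ol | C=CCCCCCCCCC[C@H](C)O | intermediate
5 | (S)-tridec-12-en-2-yl acetate | C=CCCCCCCCCC[C@H](C)OC(C)=O | intermediate
6 | (2S)-11-(1,2,4-trioxolan-3-yl)undecan-2-yl acetate (ozonide, mixture at the trioxolane carbon) | CC(=O)O[C@@H](C)CCCCCCCCCC1OCOO1 | intermediate
7 | (S)-12-oxododecan-2-yl acetate | O=CCCCCCCCCC[C@H](C)OC(C)=O | intermediate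
8 | vinylmagnesium bromide | C=C[Mg]Br | starting material
9 | (2S)-12-hydroxytetradec-13-en-2-yl acetate (C12 epimer mixture) | C=CC(O)CCCCCCCCC[C@H](C)OC(C)=O | intermediate
10 | (S)-12-oxotetradec-13-en-2-yl acetate | C=CC(=O)CCCCCCCCC[C@H](C)OC(C)=O | intermediate
11 | (2S,12Z)-12-(triethylsilyloxy)tetradec-12-en-2-yl acetate | C/C=C(\O[Si](CC)(CC)CC)CCCCCCCCC[C@H](C)OC(C)=O | intermediate
12 | methylmalonic acid | CC(C(=O)O)C(=O)O | starting material
13 | methylmalonyl dichloride (2-methylpropanedioyl dichloride) | CC(C(Cl)=O)C(Cl)=O | intermediate
14 | (15S)-15-acetoxy-2,4-dimethyl-3,5-dioxohexadecanoyl chloride (mixture at C2 and C4) | CC(C(Cl)=O)C(=O)C(C)C(=O)CCCCCCCCC[C@H](C)OC(C)=O | intermediate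
15 | (S)-11-(4-hydroxy-3,5-dimethyl-2-oxo-2H-pyran-6-yl)undecan-2-yl acetate | Cc1c(O)c(C)c(CCCCCCCCC[C@H](C)OC(C)=O)oc1=O | intermediate
16 | 6-[(10S)-10-acetoxyundecyl]-4-hydroxy-2-methoxy-3,5-dimethylpyrylium trifluoromethanesulfonate | COc1[o+]c(CCCCCCCCC[C@H](C)OC(C)=O)c(C)c(O)c1C.[O-]S(=O)(=O)C(F)(F)F | intermediate
17 | (S)-11-(6-methoxy-3,5-dimethyl-4-oxo-4H-pyran-2-yl)undecan-2-yl acetate | COc1oc(CCCCCCCCC[C@H](C)OC(C)=O)c(C)c(=O)c1C | target

**Count**
Total step count: 9. Longest linear sequence: 8 steps (steps 1 to 6, 8 and 9); step 7 is a one-step branch.

**Steps most likely to fail**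

Step 8. The HCl released may strip the silyl group before the C–C bond forms, which would return the parent ketone and lose the regiocontrol. O-acylation may also stall before ring closure, or the ketene derived from the dichloride may self-condense. The fallback builds the same ring from a linear tricarbonyl chain and sets out from aldehyde 7, so steps 4 to 6 are not needed. The dianion of ethyl 2-methyl-3-oxopentanoate (NaH, then n-BuLi, THF, 0 °C) would add through its terminal carbon to 7 at −78 °C to give ethyl (15S)-15-acetoxy-5-hydroxy-2,4-dimethyl-3-oxohexadecanoate F1. Dess–Martin oxidation would give ethyl (15S)-15-acetoxy-2,4-dimethyl-3,5-dioxohexadecanoate F2. DBU in toluene would then close the lactone with loss of ethanol, and the route is rejoined at 15.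

Step 9. Methylation may occur at the C4 oxygen instead of the C2 carbonyl oxygen, or the triflic acid formed may cleave the acetate. The fallback avoids methylating an ambident pyranone by bringing the methoxy group in as an ester, and again sets out from aldehyde 7. The dianion of methyl 2-methyl-3-oxopentanoate (NaH, then n-BuLi, THF) would add to 7 to give methyl (15S)-15-acetoxy-5-hydroxy-2,4-dimethyl-3-oxohexadecanoate F3. Dess–Martin oxidation would give methyl (15S)-15-acetoxy-2,4-dimethyl-3,5-dioxohexadecanoate F4. Cyclodehydration with PPh3 and CCl4 in THF keeps the ester methoxy group on C2 and expels only water, so it should lead directly to the 2-methoxy-4-pyranone, rejoining the route at 17.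

Step 6. 1,2-Hydrosilylation or polymerisation of the vinyl ketone may compete with the 1,4-addition, and the enol silane may hydrolyse during isolation. The fallback reaches the same regiodefined enol silane by moving a double bond, without passing through the vinyl ketone, and sets out from allylic alcohol 9. Silylation with Et3SiCl and imidazole in CH2Cl2 would give (2S)-12-(triethylsilyloxy)tetradec-13-en-2-yl acetate F5. Isomerisation of this allyl silyl ether with [Ir(cod)(PMePh2)2]PF6 (activated with H2, THF, rt) should shift the terminal double bond into conjugation with oxygen, rejoining the route at 11. The geometry of the enol double bond has no bearing on step 8.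

**Further compounds**
F1 | step 8 | ethyl (15S)-15-acetoxy-5-hydroxy-2,4-dimethyl-3-oxohexadecanoate | CCOC(=O)C(C)C(=O)C(C)C(O)CCCCCCCCC[C@H](C)OC(C)=O
F2 | step 8 | ethyl (15S)-15-acetoxy-2,4-dimethyl-3,5-dioxohexadecanoate | CCOC(=O)C(C)C(=O)C(C)C(=O)CCCCCCCCC[C@H](C)OC(C)=O
F3 | step 9 | methyl (15S)-15-acetoxy-5-hydroxy-2,4-dimethyl-3-oxohexadecanoate | COC(=O)C(C)C(=O)C(C)C(O)CCCCCCCCC[C@H](C)OC(C)=O
F4 | step 9 | methyl (15S)-15-acetoxy-2,4-dimethyl-3,5-dioxohexadecanoate | COC(=O)C(C)C(=O)C(C)C(=O)CCCCCCCCC[C@H](C)OC(C)=O
F5 | step 6 | (2S)-12-(triethylsilyloxy)tetradec-13-en-2-yl acetate | C=CC(O[Si](CC)(CC)CC)CCCCCCCCC[C@H](C)OC(C)=O
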